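No cross-coupling is asked to forge the crowded C8–C6'' bond. Instead, ring A of the 7-methoxyflavone half is grown on an alkyne that already sits on C6'' of protected apigenin. The feature exploited is the oxygen pattern of ring A around C8: C8a carries O1, C7 the methyl ether and C5 a hydroxyl. A cyclobutenone/ynol ether benzannulation delivers these three as free phenol, OMe and OBn in one operation while forming C8–C8a and C6–C7. Its precursors are tri-O-benzylapigenin carrying a methoxyethynyl group at C6'' and 3-benzyloxycyclobutenone. The single phenol then anchors ring C (aryloxyacrylate, Friedel–Crafts closure at C4a). Hydrogenolysis of five benzyl ethers ends the route.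

Key step: step 6

Assumption: the target SMILES fixes no configuration at the C8–C6'' axis, so the biaryl is made as a racemate.
Notation: unprimed locants refer to the 7-methoxyflavone half and double-primed locants to the apigenin half. Ar = 5,7-bis(benzyloxy)-2-[4-(benzyloxy)phenyl]-4-oxochromen-6-yl.

Step 1
Reactants: 1 apigenin
Product: 2 7-(benzyloxy)-2-[4-(benzyloxy)phenyl]-5-hydroxychromen-4-one
Conditions: BnBr (2.1 equiv), K2CO3 (2.2 equiv), DMF, rt
Reagents that add atoms: benzyl bromide, BrCc1ccccc1
Why: Williamson etherification: the 5-OH is hydrogen-bonded to the C4 carbonyl and is the least acidic and least nucleophilic of the three phenols, so two equivalents of benzyl bromide should stop at the 7,4'-diether.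

Step 2
Reactants: 2 7-(benzyloxy)-2-[4-(benzyloxy)phenyl]-5-hydroxychromen-4-one
Product: 3 7-(benzyloxy)-2-[4-(benzyloxy)phenyl]-5-hydroxy-6-iodochromen-4-one
Conditions: NIS (1.05 equiv), DMF, rt, dark
Reagents that add atoms: N-iodosuccinimide, O=C1CCC(=O)N1I
Why: Electrophilic aromatic iodination: in 5-hydroxy-7-alkoxyflavones neutral iodinating agents attack C6, ortho to the chelated phenol, whereas fully alkylated flavones react at C8, which is why iodination comes before the last benzylation.

Step 3
Reactants: 3 7-(benzyloxy)-2-[4-(benzyloxy)phenyl]-5-hydroxy-6-iodochromen-4-one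
Product: 4 5,7-bis(benzyloxy)-2-[4-(benzyloxy)phenyl]-6-iodochromen-4-one
Conditions: BnBr (1.5 equiv), K2CO3 (2 equiv), DMF, 65 °C
Reagents that add atoms: benzyl bromide, BrCc1ccccc1
Why: Williamson etherification under more forcing conditions breaks the chelate and caps the last phenol, which would otherwise add across a neighbouring ynol ether (benzofuran formation) and intercept ketenes later on.

Step 4
Reactants: 4 5,7-bis(benzyloxy)-2-[4-(benzyloxy)phenyl]-6-iodochromen-4-one; 5 chloroacetaldehyde dimethyl acetal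
Product: 8 5,7-bis(benzyloxy)-2-[4-(benzyloxy)phenyl]-6-(methoxyethynyl)chromen-4-one, via lithium methoxyacetylide 6 (not isolated), via methoxyethynylzinc chloride 7 (not isolated)
Conditions: 5 (3 equiv), LiNEt2 (3 equiv per 5), THF, 0 °C; ZnCl2 (2.2 equiv per 5), 0 °C to rt; then 4, Pd(PPh3)4 (5 mol %), THF, 50 °C; NaHCO3 work-up, Et3N-deactivated silica
Reagents that add atoms: none
Why: Threefold base treatment of the chloroacetal (loss of HCl and MeOH, then deprotonation) gives acetylide 6, ZnCl2 turns it into the non-basic 7 that leaves the chromenone carbonyl alone, and Negishi alkynylation of aryl iodides with alkoxyethynylzinc halides is established, the rod-like nucleophile being little hindered by the two ortho benzyloxy groups.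

Step 5
Reactants: 9 3-ethoxycyclobut-2-en-1-one
Product: 10 3-(benzyloxy)cyclobut-2-en-1-one
Conditions: BnOH (1.5 equiv), camphorsulfonic acid (5 mol %), toluene, 30–35 °C, reduced pressure (ethanol stripped)
Reagents that add atoms: benzyl alcohol, OCc1ccccc1
Why: Transetherification of a vinylogous ester (acid-catalysed addition–elimination at C3), driven by removal of ethanol and run well below the temperature at which the four-membered ring opens, gives the future O5 a group that leaves by hydrogenolysis while the methyl ether stays.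

Step 6
Reactants: 8 5,7-bis(benzyloxy)-2-[4-(benzyloxy)phenyl]-6-(methoxyethynyl)chromen-4-one; 10 3-(benzyloxy)cyclobut-2-en-1-one
Product: 15 5,7-bis(benzyloxy)-6-[4-(benzyloxy)-2-hydroxy-6-methoxyphenyl]-2-[4-(benzyloxy)phenyl]chromen-4-one, via vinylketene 11 (not isolated), via alkenylcyclobutenone 12 (not isolated), via dienylketene 13 (not isolated), via cyclohexadienone 14 (not isolated)
Conditions: 10 (2.5 equiv, syringe pump over 6 h) into 8, toluene (0.1 M), base-washed sealed vessel, argon, 110 °C then 140 °C; crude product stirred with K2CO3, MeOH–THF, rt (frees any phenol acylated by ketene)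
Reagents that add atoms: none
Why: Heating opens 10 by a conrotatory four-electron electrocyclic reaction (C1–C4 cleaved) to vinylketene 11, whose ketene C=C adds [2+2] to ynol ether 8 to give the 4-alkenylcyclobut-2-enone 12. Compound 12 reopens (four-electron, conrotatory) to dienylketene 13, which closes ring A by a disrotatory six-electron electrocyclisation in which the enol-ether CH2 terminus bonds to the ketene carbon (C4a–C8a restored) to give dienone 14, and enolisation gives phenol 15. The closest known reaction type is the Danheiser benzannulation of cyclobutenones with alkoxy- and siloxyalkynes; only the substitution is unfamiliar, namely an aryl group on the ynol ether and an alkoxy group on C3 of the cyclobutenone. The selectivity needed is the orientation of the [2+2] step: the methoxy lone pair makes the aryl-bearing alkyne carbon the nucleophilic terminus, so it bonds to the electrophilic ketene carbon (C8–C8a) and the methoxy carbon bonds to the ketene α-carbon (C7–C6), which puts OH and OMe on either side of C8 and OBn para to it. No stereocentre survives (C4 of 12 is erased on ring opening) and the C8–C6'' axis forms as a racemate. The methyl ynol ether has no β-hydrogen and so cannot fragment by retro-ene loss of an alkene at these temperatures, every phenol of 8 is capped so nothing traps the ketenes or cyclises onto the alkyne, and slow addition of excess 10 limits ketene dimerisation.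

Step 7
Reactants: 16 1-(benzyloxy)-4-ethynylbenzene
Product: 18 methyl 3-[4-(benzyloxy)phenyl]prop-2-ynoate, via lithium arylacetylide 17 (not isolated)
Conditions: n-BuLi (1.05 equiv), THF, −78 °C; ClCO2Me (1.3 equiv), −78 °C to 0 °C
Reagents that add atoms: methyl chloroformate, COC(=O)Cl
Why: Deprotonation of a terminal alkyne and C-acylation of the lithium acetylide with a chloroformate is the standard route to arylpropiolates.

Step 8
Reactants: 15 5,7-bis(benzyloxy)-6-[4-(benzyloxy)-2-hydroxy-6-methoxyphenyl]-2-[4-(benzyloxy)phenyl]chromen-4-one; 18 methyl 3-[4-(benzyloxy)phenyl]prop-2-ynoate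
Product: 19 methyl (Z)-3-[4-(benzyloxy)phenyl]-3-[2-Ar-5-(benzyloxy)-3-methoxyphenoxy]prop-2-enoate
Conditions: 18 (1.5 equiv), Cs2CO3 (0.3 equiv), dry DMF, 70 °C
Reagents that add atoms: none
Why: Oxa-Michael addition of a phenoxide to an arylpropiolate (first stage of the Ruhemann flavone synthesis): 15 has a single acidic OH, attack occurs at the aryl-bearing β-carbon (future C2), and anti addition places the aryloxy and ester groups cis, i.e. (Z).

Step 9
Reactants: 19 methyl (Z)-3-[4-(benzyloxy)phenyl]-3-[2-Ar-5-(benzyloxy)-3-methoxyphenoxy]prop-2-enoate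
Product: 20 (Z)-3-[4-(benzyloxy)phenyl]-3-[2-Ar-5-(benzyloxy)-3-methoxyphenoxy]prop-2-enoic acid
Conditions: LiOH·H2O (5 equiv), THF–MeOH–H2O, rt to 40 °C; 1 M HCl to pH 3, 0 °C
Reagents that add atoms: lithium hydroxide, [Li+].[OH-]
Why: Ordinary ester saponification: the enol ether is a vinylogous carbonate and the flavone of the apigenin half tolerates aqueous LiOH near room temperature.

Step 10
Reactants: 20 (Z)-3-[4-(benzyloxy)phenyl]-3-[2-Ar-5-(benzyloxy)-3-methoxyphenoxy]prop-2-enoic acid
Product: 22 5,4',5'',7'',4'''-penta-O-benzyl-7-O-methylagathisflavone, via mixed trifluoroacetic anhydride 21 (not isolated)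
Conditions: (CF3CO)2O (1.5 equiv), CH2Cl2, 0 °C to rt
Reagents that add atoms: none
Why: Intramolecular Friedel–Crafts acylation through the mixed anhydride, the method used for xanthones from 2-aryloxybenzoic acids: C4a is the only position the tethered acyl group can reach, it is activated by O1 and O5 (ortho) and O7 (para), the acid released equilibrates any (E)-isomer, and accidental loss of the peri 5-O-benzyl group would be harmless because the next step removes it anyway.

Step 11
Reactants: 22 5,4',5'',7'',4'''-penta-O-benzyl-7-O-methylagathisflavone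
Product: 23 7-O-methylagathisflavone (target)
Conditions: H2 (1 atm), 10 % Pd/C, THF–MeOH, rt
Reagents that add atoms: none
Why: Catalytic hydrogenolysis cleaves the five benzylic C–O bonds, while the aryl methyl ether and the two pyranone C2=C3 bonds are not touched at one atmosphere.

Compound list

1 | apigenin | O=c1cc(-c2ccc(O)cc2)oc2cc(O)cc(O)c12 | starting material
2 | 7-(benzyloxy)-2-[4-(benzyloxy)phenyl]-5-hydroxychromen-4-one | O=c1cc(-c2ccc(OCc3ccccc3)cc2)oc2cc(OCc3ccccc3)cc(O)c12 | intermediate
3 | 7-(benzyloxy)-2-[4-(benzyloxy)phenyl]-5-hydroxy-6-iodochromen-4-one | O=c1cc(-c2ccc(OCc3ccccc3)cc2)oc2cc(OCc3ccccc3)c(I)c(O)c12 | intermediate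
4 | 5,7-bis(benzyloxy)-2-[4-(benzyloxy)phenyl]-6-iodochromen-4-one | O=c1cc(-c2ccc(OCc3ccccc3)cc2)oc2cc(OCc3ccccc3)c(I)c(OCc3ccccc3)c12 | intermediate
5 | chloroacetaldehyde dimethyl acetal (2-chloro-1,1-dimethoxyethane) | COC(CCl)OC | starting material
6 | lithium methoxyacetylide | [Li]C#COC | intermediate
7 | methoxyethynylzinc chloride | COC#C[Zn]Cl | intermediate
8 | 5,7-bis(benzyloxy)-2-[4-(benzyloxy)phenyl]-6-(methoxyethynyl)chromen-4-one | COC#Cc1c(OCc2ccccc2)cc2oc(-c3ccc(OCc4ccccc4)cc3)cc(=O)c2c1OCc1ccccc1 | intermediate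
9 | 3-ethoxycyclobut-2-en-1-one | CCOC1=CC(=O)C1 | starting material
10 | 3-(benzyloxy)cyclobut-2-en-1-one | O=C1CC(OCc2ccccc2)=C1 | intermediate
11 | 3-(benzyloxy)buta-1,3-dien-1-one (vinylketene) | C=C(OCc1ccccc1)C=C=O | intermediate
12 | 2-Ar-4-[1-(benzyloxy)ethenyl]-3-methoxycyclobut-2-en-1-one (racemic) | COC1=C(c2c(OCc3ccccc3)cc3oc(-c4ccc(OCc5ccccc5)cc4)cc(=O)c3c2OCc2ccccc2)C(=O)C1C(=C)OCc1ccccc1 | intermediate
13 | (3E)-2-Ar-5-(benzyloxy)-3-methoxyhexa-1,3,5-trien-1-one (dienylketene, reacting termini cis) | O=C=C(c1c(OCc2ccccc2)cc2oc(-c3ccc(OCc4ccccc4)cc3)cc(=O)c2c1OCc1ccccc1)/C(OC)=C\C(=C)OCc1ccccc1 | intermediate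
14 | 2-Ar-5-(benzyloxy)-3-methoxycyclohexa-2,4-dien-1-one | COC1=C(c2c(OCc3ccccc3)cc3oc(-c4ccc(OCc5ccccc5)cc4)cc(=O)c3c2OCc2ccccc2)C(=O)CC(OCc2ccccc2)=C1 | intermediate
15 | 5,7-bis(benzyloxy)-6-[4-(benzyloxy)-2-hydroxy-6-methoxyphenyl]-2-[4-(benzyloxy)phenyl]chromen-4-one (2-Ar-5-(benzyloxy)-3-methoxyphenol) | COc1cc(OCc2ccccc2)cc(O)c1-c1c(OCc2ccccc2)cc2oc(-c3ccc(OCc4ccccc4)cc3)cc(=O)c2c1OCc1ccccc1 | intermediate
16 | 1-(benzyloxy)-4-ethynylbenzene | C#Cc1ccc(OCc2ccccc2)cc1 | starting material
17 | lithium [4-(benzyloxy)phenyl]acetylide | [Li]C#Cc1ccc(OCc2ccccc2)cc1 | intermediate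
18 | methyl 3-[4-(benzyloxy)phenyl]prop-2-ynoate | COC(=O)C#Cc1ccc(OCc2ccccc2)cc1 | intermediate
19 | methyl (Z)-3-[4-(benzyloxy)phenyl]-3-[2-Ar-5-(benzyloxy)-3-methoxyphenoxy]prop-2-enoate | COC(=O)/C=C(/c1ccc(OCc2ccccc2)cc1)Oc1cc(OCc2ccccc2)cc(OC)c1-c1c(OCc2ccccc2)cc2oc(-c3ccc(OCc4ccccc4)cc3)cc(=O)c2c1OCc1ccccc1 | intermediate
20 | (Z)-3-[4-(benzyloxy)phenyl]-3-[2-Ar-5-(benzyloxy)-3-methoxyphenoxy]prop-2-enoic acid | OC(=O)/C=C(/c1ccc(OCc2ccccc2)cc1)Oc1cc(OCc2ccccc2)cc(OC)c1-c1c(OCc2ccccc2)cc2oc(-c3ccc(OCc4ccccc4)cc3)cc(=O)c2c1OCc1ccccc1 | intermediate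
21 | mixed anhydride of 20 with trifluoroacetic acid | O=C(OC(=O)C(F)(F)F)/C=C(/c1ccc(OCc2ccccc2)cc1)Oc1cc(OCc2ccccc2)cc(OC)c1-c1c(OCc2ccccc2)cc2oc(-c3ccc(OCc4ccccc4)cc3)cc(=O)c2c1OCc1ccccc1 | intermediate
22 | 5,4',5'',7'',4'''-penta-O-benzyl-7-O-methylagathisflavone | COc1cc(OCc2ccccc2)c2c(=O)cc(-c3ccc(OCc4ccccc4)cc3)oc2c1-c1c(OCc2ccccc2)cc2oc(-c3ccc(OCc4ccccc4)cc3)cc(=O)c2c1OCc1ccccc1 | intermediate
23 | 7-O-methylagathisflavone | COc1cc(O)c2c(=O)cc(-c3ccc(O)cc3)oc2c1-c1c(O)cc2oc(-c3ccc(O)cc3)cc(=O)c2c1O | target

Total step count: 11. Longest linear sequence: 9 (steps 1, 2, 3, 4, 6, 8, 9, 10, 11).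

Steps most likely to fail

Step 6. This pairing of an aryl-substituted ynol ether with a 3-alkoxycyclobutenone has no direct precedent. The [2+2] capture may be slow at an alkyne carbon shielded by two ortho benzyloxy groups. Ketene 11 would then be lost to dimerisation and oligomerisation, or the cascade could stall at 12.

The fallback gives up the ring construction and makes the axis by Suzuki–Miyaura coupling of two finished flavones. It sets out from iodide 4 and comes back at 22.
- Purchased genkwanin (7-O-methylapigenin) would be benzylated twice (BnBr, K2CO3, DMF, 70 °C) to 5,4'-di-O-benzylgenkwanin F1.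
- Iodination would follow at C8, the site preferred by fully alkylated 5,7-dioxyflavones (NIS, catalytic CF3CO2H, MeCN), to give the 8-iodide F2.
- Miyaura borylation (B2pin2, PdCl2(dppf), KOAc, dioxane, 90 °C) would give the 8-pinacolboronate F3.
- Coupling of F3 with 4 (Pd2(dba)3, SPhos, K3PO4, toluene–H2O, 100 °C) should give 22, and step 11 follows.

Step 4. Coupling at the doubly ortho-substituted iodide may be slow in a medium that still carries diethylamine and lithium methoxide. The ynol ether may also be hydrated during work-up and chromatography.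

The fallback replaces the zinc acetylide made in situ by an isolated tin acetylide, so that the C–C bond forms under neutral, salt-free Stille conditions. It sets out from 6 (made from 5 as in step 4) and from 4, and comes back at 8.
- Acetylide 6 would be quenched with Bu3SnCl and the product distilled to give tributyl(methoxyethynyl)stannane F4.
- F4 would then be coupled with 4 (Pd(PPh3)4, toluene, 80 °C) to give 8.

Step 8. Conjugate addition of a crowded phenoxide may be sluggish, because the β-carbon of the propiolate is deactivated by the p-benzyloxyphenyl donor. Acyl transfer to the phenoxide could compete.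

The fallback builds ring C in the opposite bond order, C4a–C4 first and O1–C2 last. It sets out from 15 and comes back at 22.
- Magnesium-mediated ortho-formylation (MgCl2, Et3N, paraformaldehyde, MeCN, reflux) reaches only the carbon next to the phenoxide and should give the C4a salicylaldehyde F5.
- After deprotonation of the phenol with LiHMDS, lithium acetylide 17 (from 16 as in step 7) would be added at −78 °C to 0 °C to give the propargylic alcohol F6. It forms as a diastereomer mixture with respect to the axis, which is of no consequence.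
- MnO2 in CH2Cl2 would give the ynone F7.
- Et2NH in DMF would bring about 6-endo closure of the phenol onto the aryl-bearing alkyne carbon to give 22.

Further compounds
F1 | step 6 | 5-(benzyloxy)-2-[4-(benzyloxy)phenyl]-7-methoxychromen-4-one (5,4'-di-O-benzylgenkwanin) | COc1cc(OCc2ccccc2)c2c(=O)cc(-c3ccc(OCc4ccccc4)cc3)oc2c1
F2 | step 6 | 5-(benzyloxy)-2-[4-(benzyloxy)phenyl]-8-iodo-7-methoxychromen-4-one | COc1cc(OCc2ccccc2)c2c(=O)cc(-c3ccc(OCc4ccccc4)cc3)oc2c1I
F3 | step 6 | 5-(benzyloxy)-2-[4-(benzyloxy)phenyl]-7-methoxy-8-(4,4,5,5-tetramethyl-1,3,2-dioxaborolan-2-yl)chromen-4-one | COc1cc(OCc2ccccc2)c2c(=O)cc(-c3ccc(OCc4ccccc4)cc3)oc2c1B1OC(C)(C)C(C)(C)O1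
F4 | step 4 | tributyl(methoxyethynyl)stannane | CCCC[Sn](CCCC)(CCCC)C#COC
F5 | step 8 | 3-Ar-6-(benzyloxy)-2-hydroxy-4-methoxybenzaldehyde | COc1cc(OCc2ccccc2)c(C=O)c(O)c1-c1c(OCc2ccccc2)cc2oc(-c3ccc(OCc4ccccc4)cc3)cc(=O)c2c1OCc1ccccc1
F6 | step 8 | 1-[3-Ar-6-(benzyloxy)-2-hydroxy-4-methoxyphenyl]-3-[4-(benzyloxy)phenyl]prop-2-yn-1-ol (stereoisomer mixture) | COc1cc(OCc2ccccc2)c(C(O)C#Cc2ccc(OCc3ccccc3)cc2)c(O)c1-c1c(OCc2ccccc2)cc2oc(-c3ccc(OCc4ccccc4)cc3)cc(=O)c2c1OCc1ccccc1
F7 | step 8 | 1-[3-Ar-6-(benzyloxy)-2-hydroxy-4-methoxyphenyl]-3-[4-(benzyloxy)phenyl]prop-2-yn-1-one | COc1cc(OCc2ccccc2)c(C(=O)C#Cc2ccc(OCc3ccccc3)cc2)c(O)c1-c1c(OCc2ccccc2)cc2oc(-c3ccc(OCc4ccccc4)cc3)cc(=O)c2c1OCc1ccccc1
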